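**Strategy.** The six-membered ring (C1, C10–C14; bicyclo[8.4.0]tetradecane numbering, exocyclic C20 on C11 and C15 on C14) is a masked cyclohexa-1,3-diene: C11 and C14 are para and each bears one exocyclic carbon. A Michael–Wittig [3+3] annulation joins a four-carbon ester ylide (C1, C10, C11, C20) to an α′-hydroxy vinyl ketone (C12–C15), forming C11–C12 and C14=C1 and closing this ring in one operation from two achiral acyclic pieces. Asymmetric allylic alkylation then moves C14=C1 into the isopropylidene while setting C1; an Eschenmoser–Claisen shift creates the C11 methylene and C10. Olefination and Nozaki–Hiyama–Kishi closure add the ten-membered ring.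

Key step: step 3

Remark: the diphosphine enantiomer that delivers (S)-configured 12 in step 5 is the one used; a calibration run settles the choice.

Step 1
Reactants: 1 methoxyallene (1-methoxypropa-1,2-diene); 2 acetone
Product: 4 4-hydroxy-4-methylpent-1-en-3-one, via allenyl carbinol 3 (not isolated)
Conditions: n-BuLi, THF, −78 °C; acetone; then 5% aq. H2SO4, 0 °C
Reagents that add atoms: water, O
Why: α-Lithiation of the alkoxyallene, 1,2-addition to acetone and acid hydrolysis of the allenyl enol ether (alkoxyallene acyl-anion chemistry) should unmask the α′-hydroxy vinyl ketone.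

Step 2
Reactants: 5 methyl (E)-4-bromobut-2-enoate
Product: 7 methyl (E)-4-(triphenyl-λ5-phosphanylidene)but-2-enoate, via phosphonium bromide 6 (not isolated)
Conditions: PPh3, toluene, rt; then aq. NaOH, CH2Cl2, 0 °C
Reagents that add atoms: triphenylphosphine, c1ccc(cc1)P(c1ccccc1)c1ccccc1
Why: SN2 quaternisation of the allylic bromide and deprotonation give the isolable, vinylogous ester-stabilised ylide (Wittig reagent preparation).

Step 3
Reactants: 7 methyl (E)-4-(triphenyl-λ5-phosphanylidene)but-2-enoate; 4 4-hydroxy-4-methylpent-1-en-3-one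
Product: 9 methyl 4-(2-hydroxypropan-2-yl)cyclohexa-1,3-diene-1-carboxylate, via Michael adduct ylide 8 (not isolated)
Conditions: CH2Cl2, rt; then toluene, 90 °C
Reagents that add atoms: none
Why: The ylide adds through its ester-bearing γ-carbon (C11) to the unsubstituted vinyl terminus C12 (Michael addition), proton transfer from C11 regenerates the ylide at C1, and intramolecular Wittig olefination of the C14 ketone forms C14=C1 with loss of Ph3P=O. The closest known reaction type is the Michael–Wittig cyclohexadiene annulation of allylidene phosphoranes with enones (and the related 4-phosphonocrotonate Michael–Horner–Wadsworth–Emmons annulation). The six-membered ring closes in the olefination event, by 6-exo-trig attack of the ylide carbon on the ketone followed by oxaphosphetane collapse. No stereocentre is created (the diene is achiral), so only chemo- and regioselectivity are needed. The step needs conjugate addition through C11 rather than through the phosphorus-bearing carbon or direct olefination of the ketone: the ketone is flanked by the quaternary carbinol carbon and reacts slowly with a stabilised ylide, the CH2= terminus is unhindered, and only the C11 adduct can close a six-membered ring, the other adduct being able to revert.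

Step 4
Reactants: 9 methyl 4-(2-hydroxypropan-2-yl)cyclohexa-1,3-diene-1-carboxylate
Product: 10 methyl 4-[2-(methoxycarbonyloxy)propan-2-yl]cyclohexa-1,3-diene-1-carboxylate
Conditions: LiN(SiMe3)2, THF, −78 °C; ClCO2Me, −78 to 0 °C
Reagents that add atoms: methyl chloroformate, COC(=O)Cl
Why: Acylation of the lithium alkoxide of the tertiary allylic alcohol (carbonate formation) installs the leaving group for allylpalladium chemistry.

Step 5
Reactants: 10 methyl 4-[2-(methoxycarbonyloxy)propan-2-yl]cyclohexa-1,3-diene-1-carboxylate; 11 nitromethane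
Product: 12 methyl (3S)-3-(nitromethyl)-4-(propan-2-ylidene)cyclohex-1-ene-1-carboxylate
Conditions: Pd2(dba)3·CHCl3 (2.5 mol%), trans-N,N′-bis[2-(diphenylphosphino)benzoyl]cyclohexane-1,2-diamine (7.5 mol%, enantiomer giving (3S)-12), CH3NO2 (10 equiv), CH2Cl2, 0 °C to rt
Reagents that add atoms: none
Why: Tsuji–Trost asymmetric allylic alkylation: zerovalent palladium ionises the tertiary carbonate to an η3-allyl over C15–C14–C1, the nitronate attacks the less hindered ring terminus C1 (keeping the C10=C11 enoate conjugated and moving the alkene to the exocyclic C14=C15 position), and because the two allyl faces exchange by η3–η1–η3 at the CMe2 terminus the chiral diphosphine selects the face, which should set C1 as (S).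

Step 6
Reactants: 12 methyl (3S)-3-(nitromethyl)-4-(propan-2-ylidene)cyclohex-1-ene-1-carboxylate
Product: 13 (1S)-3-(methoxycarbonyl)-6-(propan-2-ylidene)cyclohex-2-ene-1-carboxylic acid
Conditions: NaNO2, AcOH, DMSO, 35 °C
Reagents that add atoms: water, O
Why: Nitrosation of the nitronate to a nitrolic acid and its hydrolytic breakdown (a mild oxidative Nef-type conversion of a primary nitroalkane into the carboxylic acid) runs under weakly acidic conditions, so the doubly allylic C1 centre should not be enolised.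

Step 7
Reactants: 13 (1S)-3-(methoxycarbonyl)-6-(propan-2-ylidene)cyclohex-2-ene-1-carboxylic acid
Product: 14 [(1S)-3-(hydroxymethyl)-6-(propan-2-ylidene)cyclohex-2-en-1-yl]methanol
Conditions: LiAlH4, Et2O, 0 °C to rt
Reagents that add atoms: none
Why: Hydride reduction of the carboxylate and 1,2-reduction of the conjugated ester give the two primary alcohols and leave no carbonyl next to C1.

Step 8
Reactants: 14 [(1S)-3-(hydroxymethyl)-6-(propan-2-ylidene)cyclohex-2-en-1-yl]methanol; 15 N,N-dimethylacetamide dimethyl acetal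
Product: 17 2-[(1S,6S)-6-(hydroxymethyl)-2-methylidene-5-(propan-2-ylidene)cyclohexyl]-N,N-dimethylacetamide, via ketene N,O-acetal 16 (not isolated)
Conditions: MeC(OMe)2NMe2 (5 equiv), xylene, 140 °C; then K2CO3, MeOH, rt
Reagents that add atoms: none
Why: Eschenmoser–Claisen rearrangement: the ketene N,O-acetal of the allylic alcohol shifts suprafacially through a chair-like transition state and forms C9–C10 on the ring face opposite the C1 hydroxymethyl group (held pseudo-axial by A(1,3) strain with the isopropylidene), so C10 should be set trans to C1 as (S) while the alkene moves to the exocyclic C11 methylene; the non-allylic alcohol cannot rearrange and is freed again in the basic methanol work-up.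

Step 9
Reactants: 17 2-[(1S,6S)-6-(hydroxymethyl)-2-methylidene-5-(propan-2-ylidene)cyclohexyl]-N,N-dimethylacetamide
Product: 18 2-[(1S,6S)-6-formyl-2-methylidene-5-(propan-2-ylidene)cyclohexyl]-N,N-dimethylacetamide
Conditions: Dess–Martin periodinane, NaHCO3, CH2Cl2, 0 °C
Reagents that add atoms: none
Why: Buffered Dess–Martin oxidation is neutral and fast, which should avoid epimerisation or alkene migration at the α-branched β,γ-unsaturated aldehyde, which is used without storage.

Step 10
Reactants: 19 trimethyl phosphonoacetate; 20 2-(2-bromoethyl)-1,3-dioxolane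
Product: 21 methyl 2-(dimethoxyphosphoryl)-4-(1,3-dioxolan-2-yl)butanoate
Conditions: NaH, NaI (cat.), DMF, 0 to 60 °C
Reagents that add atoms: none
Why: C-Alkylation of the sodium phosphonoacetate anion with a primary bromide (SN2, iodide catalysis).

Step 11
Reactants: 21 methyl 2-(dimethoxyphosphoryl)-4-(1,3-dioxolan-2-yl)butanoate
Product: 22 methyl 2-(dimethoxyphosphoryl)-5-oxopentanoate
Conditions: 1 M HCl, THF, rt
Reagents that add atoms: water, O
Why: Acid-catalysed acetal hydrolysis releases the aldehyde; the phosphonoacetate is inert.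

Step 12
Reactants: 22 methyl 2-(dimethoxyphosphoryl)-5-oxopentanoate; 23 tert-butyl (triphenyl-λ5-phosphanylidene)acetate
Product: 25 1-tert-butyl 7-methyl (2Z)-6-(dimethoxyphosphoryl)-2-iodohept-2-enedioate, via iodo ylide 24 (not isolated)
Conditions: 23, N-iodosuccinimide, K2CO3, MeCN, −20 °C; then 22, rt
Reagents that add atoms: N-iodosuccinimide, O=C1CCC(=O)N1I
Why: Iodination of the stabilised ylide followed by Wittig olefination places the ester trans to the chain, which should give the (Z)-α-iodo enoate that later puts C5 and C8 cis on the ring alkene.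

Step 13
Reactants: 18 2-[(1S,6S)-6-formyl-2-methylidene-5-(propan-2-ylidene)cyclohexyl]-N,N-dimethylacetamide; 25 1-tert-butyl 7-methyl (2Z)-6-(dimethoxyphosphoryl)-2-iodohept-2-enedioate
Product: 26 1-tert-butyl 7-methyl (2Z,6E)-6-({(1S,2S)-2-[2-(dimethylamino)-2-oxoethyl]-3-methylidene-6-(propan-2-ylidene)cyclohexyl}methylidene)-2-iodohept-2-enedioate
Conditions: LiCl, i-Pr2NEt, MeCN, 0 °C to rt
Reagents that add atoms: none
Why: Horner–Wadsworth–Emmons olefination under LiCl/amine conditions is mild enough for the epimerisable aldehyde, and an α-alkyl phosphonoacetate with an α-branched aldehyde should give the (E)-trisubstituted enoate.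

Step 14
Reactants: 26 1-tert-butyl 7-methyl (2Z,6E)-6-({(1S,2S)-2-[2-(dimethylamino)-2-oxoethyl]-3-methylidene-6-(propan-2-ylidene)cyclohexyl}methylidene)-2-iodohept-2-enedioate
Product: 27 1-tert-butyl 7-methyl (2Z,6E)-2-iodo-6-({(1S,2S)-3-methylidene-2-(2-oxoethyl)-6-(propan-2-ylidene)cyclohexyl}methylidene)hept-2-enedioate
Conditions: Cp2Zr(H)Cl (1.5 equiv), THF, rt, 20 min; then H2O, SiO2
Reagents that add atoms: none
Why: Hydrozirconation of the tertiary amide gives a zirconated hemiaminal that releases the aldehyde on work-up, a reduction that should spare the esters, the alkenyl iodide and the hindered alkenes.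

Step 15
Reactants: 27 1-tert-butyl 7-methyl (2Z,6E)-2-iodo-6-({(1S,2S)-3-methylidene-2-(2-oxoethyl)-6-(propan-2-ylidene)cyclohexyl}methylidene)hept-2-enedioate
Product: 28 7-tert-butyl 3-methyl (1S,2E,6E,10S)-8-hydroxy-11-methylidene-14-(propan-2-ylidene)bicyclo[8.4.0]tetradeca-2,6-diene-3,7-dicarboxylate (both C8 epimers)
Conditions: CrCl2 (10 equiv), NiCl2 (0.1 equiv), DMSO–THF (3:1), 0.002 M, rt
Reagents that add atoms: none
Why: Nozaki–Hiyama–Kishi reaction: nickel-catalysed insertion of divalent chromium into the C7–I bond and addition of the alkenylchromium species to the C8 aldehyde should close the ten-membered ring in the presence of both esters; the ring accommodates only the C6=C7 geometry with C5 and C8 cis, and the C8 configuration is not relied on.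

Step 16
Reactants: 28 7-tert-butyl 3-methyl (1S,2E,6E,10S)-8-hydroxy-11-methylidene-14-(propan-2-ylidene)bicyclo[8.4.0]tetradeca-2,6-diene-3,7-dicarboxylate (both C8 epimers)
Product: 29 7-tert-butyl 3-methyl (1S,2E,6E,10S)-11-methylidene-8-oxo-14-(propan-2-ylidene)bicyclo[8.4.0]tetradeca-2,6-diene-3,7-dicarboxylate
Conditions: Dess–Martin periodinane, NaHCO3, CH2Cl2, 0 °C
Reagents that add atoms: none
Why: Dess–Martin oxidation of the allylic alcohol converges both C8 epimers on one enone.

Step 17
Reactants: 29 7-tert-butyl 3-methyl (1S,2E,6E,10S)-11-methylidene-8-oxo-14-(propan-2-ylidene)bicyclo[8.4.0]tetradeca-2,6-diene-3,7-dicarboxylate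
Product: 30 7-tert-butyl 3-methyl (1S,2E,6E,8R,10S)-8-hydroxy-11-methylidene-14-(propan-2-ylidene)bicyclo[8.4.0]tetradeca-2,6-diene-3,7-dicarboxylate
Conditions: (S)-1-methyl-3,3-diphenyltetrahydro-1H,3H-pyrrolo[1,2-c][1,3,2]oxazaborole (0.2 equiv), catecholborane, toluene, −78 °C
Reagents that add atoms: none
Why: Corey–Bakshi–Shibata reduction: the oxazaborolidine distinguishes the alkenyl (large) and CH2 (small) flanks of the ketone, so the (S)-catalyst should give the (8R)-alcohol under reagent control, and catecholborane at low temperature leaves the alkenes untouched.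

Step 18
Reactants: 30 7-tert-butyl 3-methyl (1S,2E,6E,8R,10S)-8-hydroxy-11-methylidene-14-(propan-2-ylidene)bicyclo[8.4.0]tetradeca-2,6-diene-3,7-dicarboxylate
Product: 31 microeunicellol A, (1S,2E,6E,8R,10S)-8-hydroxy-3-(methoxycarbonyl)-11-methylidene-14-(propan-2-ylidene)bicyclo[8.4.0]tetradeca-2,6-diene-7-carboxylic acid
Conditions: Me3SiOTf, 2,6-lutidine, CH2Cl2, 0 °C; then aq. citric acid, MeOH
Reagents that add atoms: none
Why: Silyl triflate-mediated tert-butyl ester cleavage (loss of isobutene, then hydrolysis of the silyl ester and silyl ether) avoids protic acid, so the methyl ester, the allylic alcohol and the acid-sensitive exocyclic alkenes should survive.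

**Compound list**

1 | methoxyallene (1-methoxypropa-1,2-diene) | COC=C=C | starting material
2 | acetone | CC(C)=O | starting material
3 | 3-methoxy-2-methylpenta-3,4-dien-2-ol | COC(=C=C)C(C)(C)O | intermediate
4 | 4-hydroxy-4-methylpent-1-en-3-one | C=CC(=O)C(C)(C)O | intermediate
5 | methyl (E)-4-bromobut-2-enoate | COC(=O)/C=C/CBr | starting material
6 | [(E)-4-methoxy-4-oxobut-2-en-1-yl]triphenylphosphonium bromide | COC(=O)/C=C/C[P+](c1ccccc1)(c1ccccc1)c1ccccc1.[Br-] | intermediate
7 | methyl (E)-4-(triphenyl-λ5-phosphanylidene)but-2-enoate | COC(=O)/C=C/C=P(c1ccccc1)(c1ccccc1)c1ccccc1 | intermediate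
8 | methyl 2-(4-hydroxy-4-methyl-3-oxopentyl)-4-(triphenyl-λ5-phosphanylidene)but-2-enoate | COC(=O)C(CCC(=O)C(C)(C)O)=CC=P(c1ccccc1)(c1ccccc1)c1ccccc1 | intermediate
9 | methyl 4-(2-hydroxypropan-2-yl)cyclohexa-1,3-diene-1-carboxylate | COC(=O)C1=CC=C(CC1)C(C)(C)O | intermediate
10 | methyl 4-[2-(methoxycarbonyloxy)propan-2-yl]cyclohexa-1,3-diene-1-carboxylate | COC(=O)OC(C)(C)C1=CC=C(CC1)C(=O)OC | intermediate
11 | nitromethane | C[N+](=O)[O-] | starting material
12 | methyl (3S)-3-(nitromethyl)-4-(propan-2-ylidene)cyclohex-1-ene-1-carboxylate | COC(=O)C1=C[C@H](C[N+](=O)[O-])C(=C(C)C)CC1 | intermediate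
13 | (1S)-3-(methoxycarbonyl)-6-(propan-2-ylidene)cyclohex-2-ene-1-carboxylic acid | COC(=O)C1=C[C@H](C(=O)O)C(=C(C)C)CC1 | intermediate
14 | [(1S)-3-(hydroxymethyl)-6-(propan-2-ylidene)cyclohex-2-en-1-yl]methanol | OCC1=C[C@H](CO)C(=C(C)C)CC1 | intermediate
15 | N,N-dimethylacetamide dimethyl acetal (1,1-dimethoxy-N,N-dimethylethanamine) | CC(OC)(OC)N(C)C | starting material
16 | {(6S)-3-({[1-(dimethylamino)ethenyl]oxy}methyl)-6... written as [(1S)-3-({[1-(dimethylamino)ethenyl]oxy}methyl)-6-(propan-2-ylidene)cyclohex-2-en-1-yl]methanol | C=C(N(C)C)OCC1=C[C@H](CO)C(=C(C)C)CC1 | intermediate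
17 | 2-[(1S,6S)-6-(hydroxymethyl)-2-methylidene-5-(propan-2-ylidene)cyclohexyl]-N,N-dimethylacetamide | C=C1CCC(=C(C)C)[C@@H](CO)[C@@H]1CC(=O)N(C)C | intermediate
18 | 2-[(1S,6S)-6-formyl-2-methylidene-5-(propan-2-ylidene)cyclohexyl]-N,N-dimethylacetamide | C=C1CCC(=C(C)C)[C@@H](C=O)[C@@H]1CC(=O)N(C)C | intermediate
19 | trimethyl phosphonoacetate | COC(=O)CP(=O)(OC)OC | starting material
20 | 2-(2-bromoethyl)-1,3-dioxolane | BrCCC1OCCO1 | starting material
21 | methyl 2-(dimethoxyphosphoryl)-4-(1,3-dioxolan-2-yl)butanoate | COC(=O)C(CCC1OCCO1)P(=O)(OC)OC | intermediate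
22 | methyl 2-(dimethoxyphosphoryl)-5-oxopentanoate | COC(=O)C(CCC=O)P(=O)(OC)OC | intermediate
23 | tert-butyl (triphenyl-λ5-phosphanylidene)acetate | CC(C)(C)OC(=O)C=P(c1ccccc1)(c1ccccc1)c1ccccc1 | starting material
24 | tert-butyl iodo(triphenyl-λ5-phosphanylidene)acetate | CC(C)(C)OC(=O)C(I)=P(c1ccccc1)(c1ccccc1)c1ccccc1 | intermediate
25 | 1-tert-butyl 7-methyl (2Z)-6-(dimethoxyphosphoryl)-2-iodohept-2-enedioate | COC(=O)C(CC/C=C(/C(=O)OC(C)(C)C)I)P(=O)(OC)OC | intermediate
26 | 1-tert-butyl 7-methyl (2Z,6E)-6-({(1S,2S)-2-[2-(dimethylamino)-2-oxoethyl]-3-methylidene-6-(propan-2-ylidene)cyclohexyl}methylidene)-2-iodohept-2-enedioate | C=C1CCC(=C(C)C)[C@@H](/C=C(/C(=O)OC)CC/C=C(/C(=O)OC(C)(C)C)I)[C@@H]1CC(=O)N(C)C | intermediate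
27 | 1-tert-butyl 7-methyl (2Z,6E)-2-iodo-6-({(1S,2S)-3-methylidene-2-(2-oxoethyl)-6-(propan-2-ylidene)cyclohexyl}methylidene)hept-2-enedioate | C=C1CCC(=C(C)C)[C@@H](/C=C(/C(=O)OC)CC/C=C(/C(=O)OC(C)(C)C)I)[C@@H]1CC=O | intermediate
28 | 7-tert-butyl 3-methyl (1S,2E,6E,10S)-8-hydroxy-11-methylidene-14-(propan-2-ylidene)bicyclo[8.4.0]tetradeca-2,6-diene-3,7-dicarboxylate (C8 epimers) | C=C1CCC(=C(C)C)[C@H]2/C=C(/C(=O)OC)CC/C=C(/C(=O)OC(C)(C)C)C(O)C[C@H]12 | intermediate
29 | 7-tert-butyl 3-methyl (1S,2E,6E,10S)-11-methylidene-8-oxo-14-(propan-2-ylidene)bicyclo[8.4.0]tetradeca-2,6-diene-3,7-dicarboxylate | C=C1CCC(=C(C)C)[C@H]2/C=C(/C(=O)OC)CC/C=C(/C(=O)OC(C)(C)C)C(=O)C[C@H]12 | intermediate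
30 | 7-tert-butyl 3-methyl (1S,2E,6E,8R,10S)-8-hydroxy-11-methylidene-14-(propan-2-ylidene)bicyclo[8.4.0]tetradeca-2,6-diene-3,7-dicarboxylate | C=C1CCC(=C(C)C)[C@H]2/C=C(/C(=O)OC)CC/C=C(/C(=O)OC(C)(C)C)[C@H](O)C[C@H]12 | intermediate
31 | microeunicellol A, (1S,2E,6E,8R,10S)-8-hydroxy-3-(methoxycarbonyl)-11-methylidene-14-(propan-2-ylidene)bicyclo[8.4.0]tetradeca-2,6-diene-7-carboxylic acid | C=C1CCC(=C(C)C)[C@H]2/C=C(/C(=O)OC)CC/C=C(/C(=O)O)[C@H](O)C[C@H]12 | target

**Step count.** 18 steps in total. Longest linear sequence: 14 steps (steps 1, 3–9, 13–18).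

**Steps most likely to fail**

1. Step 5: the allylpalladium intermediate may be captured with poor enantiofacial discrimination. The fallback sets out from carbonate 10, which is alkylated with nitromethane under an achiral catalyst (Pd(PPh3)4, CH2Cl2) to racemic methyl 3-(nitromethyl)-4-(propan-2-ylidene)cyclohex-1-ene-1-carboxylate F1. This is converted (NaNO2, AcOH, DMSO) into racemic 3-(methoxycarbonyl)-6-(propan-2-ylidene)cyclohex-2-ene-1-carboxylic acid F2. Classical resolution by crystallisation with 1-phenylethylamine (whichever enantiomer makes the (1S)-acid salt the less soluble one) gives 1-phenylethylammonium (1S)-3-(methoxycarbonyl)-6-(propan-2-ylidene)cyclohex-2-ene-1-carboxylate F3, and acidification with 1 M HCl returns the route at acid 13.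

2. Step 15: reduction of the C–I bond or oligomerisation may outrun closure of the strained ten-membered ring. The fallback sets out from amide 17 and closes the ring by olefination instead. Cp2Zr(H)Cl gives 2-[(1S,6S)-6-(hydroxymethyl)-2-methylidene-5-(propan-2-ylidene)cyclohexyl]acetaldehyde F4. An intermolecular Nozaki–Hiyama–Kishi coupling with iodide 25 (CrCl2, NiCl2 cat., DMSO) gives 1-tert-butyl 7-methyl (2E)-6-(dimethoxyphosphoryl)-2-{1-hydroxy-2-[(1S,6S)-6-(hydroxymethyl)-2-methylidene-5-(propan-2-ylidene)cyclohexyl]ethyl}hept-2-enedioate F5. Dess–Martin oxidation of both alcohols gives 1-tert-butyl 7-methyl (2E)-6-(dimethoxyphosphoryl)-2-{[(1S,6S)-6-formyl-2-methylidene-5-(propan-2-ylidene)cyclohexyl]acetyl}hept-2-enedioate F6. Intramolecular Horner–Wadsworth–Emmons olefination at high dilution (LiCl, i-Pr2NEt, MeCN) then returns the route at enone 29.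

3. Step 3: direct olefination of the ketone, attack through the phosphorus-bearing carbon or polymerisation of the enone may compete with the productive conjugate addition. The fallback sets out from bromide 5 and enone 4 and uses a phosphonate carbanion. Arbuzov reaction of 5 with P(OMe)3 gives methyl (E)-4-(dimethoxyphosphoryl)but-2-enoate F7. Enone 4 is silylated (Et3SiOTf, 2,6-lutidine) to 4-methyl-4-(triethylsilyloxy)pent-1-en-3-one F8. Tandem Michael addition–Horner–Wadsworth–Emmons annulation of F7 with F8 (LiN(SiMe3)2, THF, −78 °C to rt) gives methyl 4-[2-(triethylsilyloxy)propan-2-yl]cyclohexa-1,3-diene-1-carboxylate F9. Desilylation (AcOH, THF, H2O) returns the route at diene 9.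

**Further compounds**

F1 | step 5 | methyl 3-(nitromethyl)-4-(propan-2-ylidene)cyclohex-1-ene-1-carboxylate (racemic) | COC(=O)C1=CC(C[N+](=O)[O-])C(=C(C)C)CC1
F2 | step 5 | 3-(methoxycarbonyl)-6-(propan-2-ylidene)cyclohex-2-ene-1-carboxylic acid (racemic) | COC(=O)C1=CC(C(=O)O)C(=C(C)C)CC1
F3 | step 5 | 1-phenylethylammonium (1S)-3-(methoxycarbonyl)-6-(propan-2-ylidene)cyclohex-2-ene-1-carboxylate (single amine enantiomer, drawn without its configuration) | CC([NH3+])c1ccccc1.[O-]C(=O)[C@H]1C=C(C(=O)OC)CCC1=C(C)C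
F4 | step 15 | 2-[(1S,6S)-6-(hydroxymethyl)-2-methylidene-5-(propan-2-ylidene)cyclohexyl]acetaldehyde | C=C1CCC(=C(C)C)[C@@H](CO)[C@@H]1CC=O
F5 | step 15 | 1-tert-butyl 7-methyl (2E)-6-(dimethoxyphosphoryl)-2-{1-hydroxy-2-[(1S,6S)-6-(hydroxymethyl)-2-methylidene-5-(propan-2-ylidene)cyclohexyl]ethyl}hept-2-enedioate | C=C1CCC(=C(C)C)[C@@H](CO)[C@@H]1CC(O)/C(C(=O)OC(C)(C)C)=C\CCC(C(=O)OC)P(=O)(OC)OC
F6 | step 15 | 1-tert-butyl 7-methyl (2E)-6-(dimethoxyphosphoryl)-2-{[(1S,6S)-6-formyl-2-methylidene-5-(propan-2-ylidene)cyclohexyl]acetyl}hept-2-enedioate | C=C1CCC(=C(C)C)[C@@H](C=O)[C@@H]1CC(=O)/C(C(=O)OC(C)(C)C)=C\CCC(C(=O)OC)P(=O)(OC)OC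
F7 | step 3 | methyl (E)-4-(dimethoxyphosphoryl)but-2-enoate | COC(=O)/C=C/CP(=O)(OC)OC
F8 | step 3 | 4-methyl-4-(triethylsilyloxy)pent-1-en-3-one | C=CC(=O)C(C)(C)O[Si](CC)(CC)CC
F9 | step 3 | methyl 4-[2-(triethylsilyloxy)propan-2-yl]cyclohexa-1,3-diene-1-carboxylate | COC(=O)C1=CC=C(CC1)C(C)(C)O[Si](CC)(CC)CC
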